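## Retrosynthetic overview

1. Target 17 is (2S)-6-alkenylnaringenin; the last step is global MOM removal from 15, and ring C is the last ring formed.
2. Key disconnection C4–C4a and O1–C8a: ring C (O1, C2, C3, C4, C4a, C8a) arises from the four-membered (S)-β-lactone 11, which already holds O1, C2, C3 and C4, by formal insertion of the arene carbons C4a–C8a of fluoroarene 5 into its acyl C4–O1 bond (4 → 6 ring expansion).
3. Enabling feature: O1–C2(aryl)–C3–C4(=O) is a β-oxy-acyl unit, i.e. a β-lactone. With F on C8a the A ring is symmetric about the C6···C8a axis, so its only C–H (C4a ≡ C8, between F and OMOM) can be lithiated, and the C8a–F bond ortho to the new C4 ketone is the SNAr site.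
4. Arene 5: 5-fluororesorcinol → iodination between the OH groups → MOM → Heck with (S)-β-citronellene (chiral pool sets C3', E-alkene). Lactone 11: 4'-hydroxyacetophenone → MOM → Claisen → Noyori transfer hydrogenation (sets C2) → hydrolysis → lactonization.
5. Ring order: rings A and B are purchased; β-lactone ring (step 8) → ring C (step 9).

Key step: step 9

Assumption: 5-fluororesorcinol (1) and (S)-β-citronellene (4) are taken as purchasable; 1 is otherwise one BBr3 demethylation away from 1-fluoro-3,5-dimethoxybenzene.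

## Route

Step 1
Reactants: 1 5-fluororesorcinol
Product: 2 5-fluoro-2-iodobenzene-1,3-diol
Conditions: I2 (1.05 equiv), NaHCO3 (1.1 equiv), H2O/THF, 0 °C → rt
Reagents that add atoms: iodine, II
Why: Electrophilic aromatic iodination of the resorcinol under bicarbonate should go to the position between the two hydroxyls, as with resorcinol and orcinol, the fluorine further disfavouring the 4/6 positions.

Step 2
Reactants: 2 5-fluoro-2-iodobenzene-1,3-diol
Product: 3 5-fluoro-2-iodo-1,3-bis(methoxymethoxy)benzene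
Conditions: MOMCl (2.6 equiv), i-Pr2NEt (3 equiv), CH2Cl2, 0 °C → rt
Reagents that add atoms: chloromethyl methyl ether, COCCl
Why: Williamson-type O-alkylation of both phenols installs acetal ethers that survive organolithiums and later direct the ortho-metalation.

Step 3
Reactants: 3 5-fluoro-2-iodo-1,3-bis(methoxymethoxy)benzene; 4 (S)-3,7-dimethylocta-1,6-diene ((S)-β-citronellene, 2 equiv)
Product: 5 2-[(1E,3S)-3,7-dimethylocta-1,6-dien-1-yl]-5-fluoro-1,3-bis(methoxymethoxy)benzene
Conditions: Pd(OAc)2 (5 mol %), n-Bu4NCl, NaHCO3, DMF, 70 °C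
Reagents that add atoms: none
Why: Mizoroki–Heck arylation, in which the aryl–Pd adds to the terminal vinyl carbon and syn β-hydride elimination from the benzylic CH2 should give the conjugated E-alkene, while the allylic stereocenter of 4 is not involved and is carried through.

Step 4
Reactants: 6 4'-hydroxyacetophenone
Product: 7 1-[4-(methoxymethoxy)phenyl]ethan-1-one
Conditions: MOMCl (1.3 equiv), i-Pr2NEt (1.5 equiv), CH2Cl2, 0 °C → rt
Reagents that add atoms: chloromethyl methyl ether, COCCl
Why: Williamson-type O-alkylation of the phenol gives a base-stable MOM ether.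

Step 5
Reactants: 7 1-[4-(methoxymethoxy)phenyl]ethan-1-one
Product: 8 ethyl 3-[4-(methoxymethoxy)phenyl]-3-oxopropanoate
Conditions: NaH (2.2 equiv), (EtO)2CO (3 equiv), THF, reflux; AcOH quench
Reagents that add atoms: diethyl carbonate, CCOC(=O)OCC
Why: Crossed Claisen condensation (C-ethoxycarbonylation of the methyl ketone enolate), driven to completion by formation of the β-keto ester enolate.

Step 6
Reactants: 8 ethyl 3-[4-(methoxymethoxy)phenyl]-3-oxopropanoate
Product: 9 ethyl (3S)-3-hydroxy-3-[4-(methoxymethoxy)phenyl]propanoate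
Conditions: RuCl[(S,S)-TsDPEN](p-cymene) (1 mol %), HCO2H/Et3N (5:2), DMF, 30 °C
Reagents that add atoms: none
Why: Noyori asymmetric transfer hydrogenation of the aryl ketone, where the (S,S)-catalyst is expected, by analogy with acetophenone-type substrates, to deliver hydride to the face giving the (S)-carbinol that becomes C2 of the target.

Step 7
Reactants: 9 ethyl (3S)-3-hydroxy-3-[4-(methoxymethoxy)phenyl]propanoate
Product: 10 (3S)-3-hydroxy-3-[4-(methoxymethoxy)phenyl]propanoic acid
Conditions: LiOH·H2O (2 equiv), THF/H2O, 0 °C → rt; cold 1 M HCl to pH 3–4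
Reagents that add atoms: lithium hydroxide, [Li+].[OH-]
Why: Ester saponification (acyl–oxygen cleavage) does not touch the carbinol center, and the MOM ether is stable to base and to brief cold dilute acid.

Step 8
Reactants: 10 (3S)-3-hydroxy-3-[4-(methoxymethoxy)phenyl]propanoic acid
Product: 11 (4S)-4-[4-(methoxymethoxy)phenyl]oxetan-2-one
Conditions: PhSO2Cl (2 equiv), pyridine, 0–4 °C, 16 h; cold work-up, use at once
Reagents that add atoms: none
Why: Carboxyl-activation lactonization through the mixed sulfonic anhydride (4-exo-trig acyl substitution by the β-hydroxyl) retains configuration because the benzylic C–O bond is never broken.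

Step 9
Reactants: 5 2-[(1E,3S)-3,7-dimethylocta-1,6-dien-1-yl]-5-fluoro-1,3-bis(methoxymethoxy)benzene; 11 (4S)-4-[4-(methoxymethoxy)phenyl]oxetan-2-one (1.3 equiv)
Product: 15 (2S)-6-[(1E,3S)-3,7-dimethylocta-1,6-dien-1-yl]-5,7-bis(methoxymethoxy)-2-[4-(methoxymethoxy)phenyl]-2,3-dihydro-4H-chromen-4-one, via aryllithium 12 (not isolated), via lactone adduct 13 (not isolated), via lithium keto-alkoxide 14 (not isolated)
Conditions: LiTMP (1.05 equiv, from TMPH/n-BuLi), THF, −78 °C, 1 h; cannulate into 11, THF, −78 °C, 30 min; DMPU, −78 → 0 °C; AcOH quench at 0 °C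
Reagents that add atoms: none
Why: Proposed new method: a one-flask two-atom ring expansion of a β-lactone by an o-fluoroaryllithium, reasoned as follows: LiTMP removes the only kind of ring proton in 5 (between F and OMOM) to give 12, which as a hard nucleophile attacks the strained lactone carbonyl (acyl–oxygen cleavage, the usual course of organolithium additions to β-lactones) through adduct 13 to the keto-alkoxide 14, and this alkoxide then displaces the fluoride now ortho to the new C4 ketone by addition–elimination (SNAr through a carbonyl-stabilised Meisenheimer complex, LiF as sink). The closest known reaction types are aryne σ-insertion into acyl–heteroatom and acyl–carbon bonds of small rings, and the stepwise acylation/intramolecular SNAr route from o-fluoroaryl β-hydroxy ketones to chroman-4-ones; fluorine acts as ortho-director, latent electrophilic site and leaving group and is lost in the same step. Ring C is closed in the 6-exo mode at C8a (O1–C8a) after the C4–C4a bond has been formed intermolecularly, so O1, C2, C3 and C4 stay connected as in 11 except for the single C4–O1 bond into which C4a–C8a are inserted. No new stereocenter is formed, and C2 is carried over from 11 with retention because neither its C–O nor its C–C bond is broken. Regiochemistry is fixed by the substrate (one kind of C–H in 5; fluoride is a far better nucleofuge than the ortho OMOM), chemoselectivity by the hard aryllithium at −78 °C with inverse addition to excess lactone, and stereochemical integrity requires ring closure to outrun retro-aldol cleavage and E1cB loss from 14, for which the chelated lithium aldolate is kept cold and the SNAr is accelerated with DMPU.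

Step 10
Reactants: 15 (2S)-6-[(1E,3S)-3,7-dimethylocta-1,6-dien-1-yl]-5,7-bis(methoxymethoxy)-2-[4-(methoxymethoxy)phenyl]-2,3-dihydro-4H-chromen-4-one
Product: 17 (2S)-6-[(1E,3S)-3,7-dimethylocta-1,6-dien-1-yl]-5,7-dihydroxy-2-(4-hydroxyphenyl)-2,3-dihydro-4H-chromen-4-one (target), via tris(trimethylsilyl) ether 16 (not isolated)
Conditions: TMSOTf (7 equiv), 2,2'-bipyridyl (10 equiv), MeCN, 0 °C → rt; then H2O, rt
Reagents that add atoms: none
Why: Silyl triflate/bipyridyl-mediated exchange of the aryl MOM ethers for TMS ethers followed by hydrolysis is non-protic and buffered, so neither the acid-labile dienyl chain next to the freed phenols nor the base-labile flavanone (C2) should be harmed.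

## Compound list

1 | 5-fluororesorcinol (5-fluorobenzene-1,3-diol) | Oc1cc(F)cc(O)c1 | starting material
2 | 5-fluoro-2-iodobenzene-1,3-diol | Oc1cc(F)cc(O)c1I | intermediate
3 | 5-fluoro-2-iodo-1,3-bis(methoxymethoxy)benzene | COCOc1cc(F)cc(OCOC)c1I | intermediate
4 | (S)-3,7-dimethylocta-1,6-diene ((S)-β-citronellene) | CC(C)=CCC[C@H](C)C=C | starting material
5 | 2-[(1E,3S)-3,7-dimethylocta-1,6-dien-1-yl]-5-fluoro-1,3-bis(methoxymethoxy)benzene | CC(C)=CCC[C@H](C)/C=C/c1c(OCOC)cc(F)cc1OCOC | intermediate
6 | 4'-hydroxyacetophenone | CC(=O)c1ccc(O)cc1 | starting material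
7 | 1-[4-(methoxymethoxy)phenyl]ethan-1-one | CC(=O)c1ccc(OCOC)cc1 | intermediate
8 | ethyl 3-[4-(methoxymethoxy)phenyl]-3-oxopropanoate | CCOC(=O)CC(=O)c1ccc(OCOC)cc1 | intermediate
9 | ethyl (3S)-3-hydroxy-3-[4-(methoxymethoxy)phenyl]propanoate | CCOC(=O)C[C@@H](c1ccc(OCOC)cc1)O | intermediate
10 | (3S)-3-hydroxy-3-[4-(methoxymethoxy)phenyl]propanoic acid | OC(=O)C[C@@H](c1ccc(OCOC)cc1)O | intermediate
11 | (4S)-4-[4-(methoxymethoxy)phenyl]oxetan-2-one | O=C1C[C@@H](c2ccc(OCOC)cc2)O1 | intermediate
12 | {3-[(1E,3S)-3,7-dimethylocta-1,6-dien-1-yl]-6-fluoro-2,4-bis(methoxymethoxy)phenyl}lithium (not isolated) | [Li]c1c(F)cc(OCOC)c(/C=C/[C@@H](C)CCC=C(C)C)c1OCOC | intermediate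
13 | lithium (4S)-2-{3-[(1E,3S)-3,7-dimethylocta-1,6-dien-1-yl]-6-fluoro-2,4-bis(methoxymethoxy)phenyl}-4-[4-(methoxymethoxy)phenyl]oxetan-2-olate, epimers at the hemiketal carbon (not isolated) | [Li+].[O-]C1(c2c(F)cc(OCOC)c(/C=C/[C@@H](C)CCC=C(C)C)c2OCOC)C[C@@H](c2ccc(OCOC)cc2)O1 | intermediate
14 | lithium (1S)-3-{3-[(1E,3S)-3,7-dimethylocta-1,6-dien-1-yl]-6-fluoro-2,4-bis(methoxymethoxy)phenyl}-1-[4-(methoxymethoxy)phenyl]-3-oxopropan-1-olate (not isolated) | [Li+].[O-][C@@H](CC(=O)c1c(F)cc(OCOC)c(/C=C/[C@@H](C)CCC=C(C)C)c1OCOC)c1ccc(OCOC)cc1 | intermediate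
15 | (2S)-6-[(1E,3S)-3,7-dimethylocta-1,6-dien-1-yl]-5,7-bis(methoxymethoxy)-2-[4-(methoxymethoxy)phenyl]-2,3-dihydro-4H-chromen-4-one | CC(C)=CCC[C@H](C)/C=C/c1c(OCOC)cc2c(c1OCOC)C(=O)C[C@@H](c1ccc(OCOC)cc1)O2 | intermediate
16 | (2S)-6-[(1E,3S)-3,7-dimethylocta-1,6-dien-1-yl]-5,7-bis(trimethylsilyloxy)-2-[4-(trimethylsilyloxy)phenyl]-2,3-dihydro-4H-chromen-4-one (not isolated) | CC(C)=CCC[C@H](C)/C=C/c1c(O[Si](C)(C)C)cc2c(c1O[Si](C)(C)C)C(=O)C[C@@H](c1ccc(O[Si](C)(C)C)cc1)O2 | intermediate
17 | (2S)-6-[(1E,3S)-3,7-dimethylocta-1,6-dien-1-yl]-5,7-dihydroxy-2-(4-hydroxyphenyl)-2,3-dihydro-4H-chromen-4-one | CC(C)=CCC[C@H](C)/C=C/c1c(O)cc2c(c1O)C(=O)C[C@@H](c1ccc(O)cc1)O2 | target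

## Step count and risks

Total steps: 10. Longest linear sequence: 7 steps (6 → 7 → 8 → 9 → 10 → 11 → 15 → 17).

**Step 9 (proposed new method).** The lithium aldolate 14 may undergo retro-aldol cleavage or E1cB dehydration before the SNAr closure, which would erode the configuration at C2. The lactone may also be deprotonated or lose CO2 instead of being acylated, and proton transfer from the product ketone to 14 could open the flavanone. The fallback uses known chemistry, sets out from 9 and 5, and returns at 15. Hydroxy ester 9 is silylated (TBSCl, imidazole, DMF) to ethyl (3S)-3-[(tert-butyldimethylsilyl)oxy]-3-[4-(methoxymethoxy)phenyl]propanoate F1. This is converted with MeNH(OMe)·HCl/i-PrMgCl (THF, −20 °C) into (3S)-3-[(tert-butyldimethylsilyl)oxy]-N-methoxy-3-[4-(methoxymethoxy)phenyl]-N-methylpropanamide F2. Aryllithium 12 (from 5, LiTMP, THF, −78 °C) is then added to F2 in a Weinreb ketone synthesis; the chelated adduct prevents over-addition and keeps the carbinol masked, so work-up should give the β-silyloxy ketone (3S)-3-[(tert-butyldimethylsilyl)oxy]-1-{3-[(1E,3S)-3,7-dimethylocta-1,6-dien-1-yl]-6-fluoro-2,4-bis(methoxymethoxy)phenyl}-3-[4-(methoxymethoxy)phenyl]propan-1-one F3. Fluoride (TBAF, THF, 0 °C, or CsF, DMF) then releases the alkoxide gradually, in the absence of amide or aryllithium bases, and intramolecular SNAr at the C–F bond should give 15.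

**Step 3.** Carbopalladation by the di-ortho-substituted, electron-rich aryl–Pd may be slow, and β-hydride elimination towards C3' could cause double-bond migration and loss of the stereocenter. The fallback sets out from 4 and 3 and returns at 5. A boryl-Heck reaction of 4 (B-chlorocatecholborane, Pd/bulky phosphine, amine base; pinacol work-up) should give 2-[(1E,3S)-3,7-dimethylocta-1,6-dien-1-yl]-4,4,5,5-tetramethyl-1,3,2-dioxaborolane F4. Suzuki–Miyaura coupling of F4 with 3 (Pd(OAc)2/SPhos, K3PO4, THF/H2O, 60 °C) then gives 5. This moves the C–C bond formation from a hindered carbopalladation to a transmetalation, which is reliable for 2,6-dialkoxyaryl iodides.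

**Step 10.** Cationic cyclisation of the dienyl chain onto the freed ortho phenols could be triggered by the silyl triflate or during hydrolysis, and cleavage at O7/O4' may be incomplete. The fallback sets out from 3 and 11 and returns at 17; it removes the MOM groups before the diene exists.
- Iodine–lithium exchange on 3 (n-BuLi, THF, −78 °C) and TMSCl give [4-fluoro-2,6-bis(methoxymethoxy)phenyl]trimethylsilane F5; the silyl group blocks the position between the OMOM groups.
- Ring expansion of 11 with lithiated F5 under the conditions of step 9 gives (2S)-5,7-bis(methoxymethoxy)-2-[4-(methoxymethoxy)phenyl]-6-(trimethylsilyl)-2,3-dihydro-4H-chromen-4-one F6.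
- Ipso-iododesilylation (ICl, CH2Cl2, −78 °C) gives (2S)-6-iodo-5,7-bis(methoxymethoxy)-2-[4-(methoxymethoxy)phenyl]-2,3-dihydro-4H-chromen-4-one F7.
- Acetal solvolysis (HCl, MeOH, rt), harmless without the diene, gives (2S)-5,7-dihydroxy-2-(4-hydroxyphenyl)-6-iodo-2,3-dihydro-4H-chromen-4-one F8.
- A Heck reaction of F8 with 4 under the conditions of step 3 attaches the side chain last and gives 17 directly.

## Further compounds

F1 | step 9 | ethyl (3S)-3-[(tert-butyldimethylsilyl)oxy]-3-[4-(methoxymethoxy)phenyl]propanoate | CCOC(=O)C[C@@H](c1ccc(OCOC)cc1)O[Si](C)(C)C(C)(C)C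
F2 | step 9 | (3S)-3-[(tert-butyldimethylsilyl)oxy]-N-methoxy-3-[4-(methoxymethoxy)phenyl]-N-methylpropanamide | CON(C)C(=O)C[C@@H](c1ccc(OCOC)cc1)O[Si](C)(C)C(C)(C)C
F3 | step 9 | (3S)-3-[(tert-butyldimethylsilyl)oxy]-1-{3-[(1E,3S)-3,7-dimethylocta-1,6-dien-1-yl]-6-fluoro-2,4-bis(methoxymethoxy)phenyl}-3-[4-(methoxymethoxy)phenyl]propan-1-one | CC(C)=CCC[C@H](C)/C=C/c1c(OCOC)cc(F)c(c1OCOC)C(=O)C[C@@H](c1ccc(OCOC)cc1)O[Si](C)(C)C(C)(C)C
F4 | step 3 | 2-[(1E,3S)-3,7-dimethylocta-1,6-dien-1-yl]-4,4,5,5-tetramethyl-1,3,2-dioxaborolane | CC(C)=CCC[C@H](C)/C=C/B1OC(C)(C)C(C)(C)O1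
F5 | step 10 | [4-fluoro-2,6-bis(methoxymethoxy)phenyl]trimethylsilane | COCOc1cc(F)cc(OCOC)c1[Si](C)(C)C
F6 | step 10 | (2S)-5,7-bis(methoxymethoxy)-2-[4-(methoxymethoxy)phenyl]-6-(trimethylsilyl)-2,3-dihydro-4H-chromen-4-one | C[Si](C)(C)c1c(OCOC)cc2c(c1OCOC)C(=O)C[C@@H](c1ccc(OCOC)cc1)O2
F7 | step 10 | (2S)-6-iodo-5,7-bis(methoxymethoxy)-2-[4-(methoxymethoxy)phenyl]-2,3-dihydro-4H-chromen-4-one | Ic1c(OCOC)cc2c(c1OCOC)C(=O)C[C@@H](c1ccc(OCOC)cc1)O2
F8 | step 10 | (2S)-5,7-dihydroxy-2-(4-hydroxyphenyl)-6-iodo-2,3-dihydro-4H-chromen-4-one | Ic1c(O)cc2c(c1O)C(=O)C[C@@H](c1ccc(O)cc1)O2
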